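**Plan**

- Ring letters: A is the terminal 3,5-dihydroxyphenoxy ring, B/C the dibenzofuran, D the second benzo ring of the dibenzo-1,4-dioxin, E–F the biaryl, G and H the two outer phenoxy rings. All sixteen OH groups are carried as OMe.
- Cuts, in retrosynthetic order: (i) sixteen O–Me bonds; (ii) the dioxin C–O bond between ring C C-1 (dibenzofuran numbering) and the ring D oxygen, opened to a C–H and a free phenol; (iii) the ring C–O–ring D ether (SNAr on an ortho-fluorobenzaldehyde whose CHO then becomes that phenol by Baeyer–Villiger oxidation); (iv) the D–O–E ether (Ullmann); (v) the E–F biaryl bond (Negishi); (vi) the F–O–G and G–O–H ethers (SNAr/Baeyer–Villiger); (vii) the dibenzofuran C–C bond, the A–O–B ether and the B–O–C ether.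
- Forward order: chain H→G→F→E, then ring D is added; separately ring C→B→A and furan closure; union of the two halves; the dioxin ring closes last. One fluoroaldehyde (2) supplies rings B, D, F and G.
- Enabling feature: in 31 the only free OH sits on ring D ortho to the ether oxygen that joins ring D to ring C. On ring C that ether oxygen has one ortho C–H (C-1) and one ortho C–OMe, so a metal held on the phenoxide can close only a six-membered 1,4-dioxin, and only there. Every other diaryl ether has a ring with both ortho positions blocked.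
- Stereochemistry: the target has no stereocentre; nothing has to be set.

Key step: step 20

Assumption: the target carries no stereodescriptor, so the tetra-ortho-substituted E–F biaryl axis is formed without control of its sense (racemic if it is configurationally stable).

**Route**

Step 1
Reactants: 1 2,4,6-trimethoxyphenol; 2 2-fluoro-4,6-dimethoxybenzaldehyde
Product: 3 2,4-dimethoxy-6-(2,4,6-trimethoxyphenoxy)benzaldehyde
Conditions: K2CO3, DMF, 120 °C
Reagents that add atoms: none
Why: Nucleophilic aromatic substitution (SNAr), because the fluorine of 2 is ortho to the formyl group, which stabilises the Meisenheimer adduct, so the hindered but electron-rich phenoxide of 1 should displace it and form the G–O–H ether.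

Step 2
Reactants: 3
Product: 5 2,4-dimethoxy-6-(2,4,6-trimethoxyphenoxy)phenol, via aryl formate 4 (not isolated)
Conditions: mCPBA, CH2Cl2, 0 °C to rt; then K2CO3 (cat.), MeOH, rt
Reagents that add atoms: mCPBA, OOC(=O)c1cccc(Cl)c1
Why: Baeyer–Villiger (Dakin-type) oxidation, in which the trioxygenated aryl group migrates in preference to hydrogen and methanolysis of the formate frees a phenol at the carbon that carried the formyl group.

Step 3
Reactants: 5; 2
Product: 6 2-[2,4-dimethoxy-6-(2,4,6-trimethoxyphenoxy)phenoxy]-4,6-dimethoxybenzaldehyde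
Conditions: Cs2CO3, DMSO, 120 °C
Reagents that add atoms: none
Why: SNAr again, the 2,6-disubstituted phenoxide of 5 attacking the unhindered ortho-fluoro carbon activated by the formyl group to form the F–O–G ether.

Step 4
Reactants: 6
Product: 8 2-[2,4-dimethoxy-6-(2,4,6-trimethoxyphenoxy)phenoxy]-4,6-dimethoxyphenol, via aryl formate 7 (not isolated)
Conditions: mCPBA, CH2Cl2, 0 °C to rt; then K2CO3 (cat.), MeOH, rt
Reagents that add atoms: mCPBA, OOC(=O)c1cccc(Cl)c1
Why: Baeyer–Villiger oxidation with migration of the electron-rich aryl group, followed by formate methanolysis, should give the ring F phenol.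

Step 5
Reactants: 8
Product: 9 2-[2,4-dimethoxy-6-(2,4,6-trimethoxyphenoxy)phenoxy]-4,6-dimethoxyphenyl trifluoromethanesulfonate
Conditions: PhNTf2, Cs2CO3, DMF, rt
Reagents that add atoms: N-phenylbis(trifluoromethanesulfonimide), O=S(=O)(N(c1ccccc1)S(=O)(=O)C(F)(F)F)C(F)(F)F
Why: O-Sulfonylation of the phenoxide with a mild triflyl donor that leaves the electron-rich rings untouched turns the former formyl carbon into a cross-coupling electrophile.

Step 6
Reactants: 10 3,5-dimethoxyphenol
Product: 11 1,3-dimethoxy-5-(methoxymethoxy)benzene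
Conditions: MOMCl, iPr2NEt, CH2Cl2, 0 °C to rt
Reagents that add atoms: chloromethyl methyl ether, COCCl
Why: O-Alkylation of the phenol (MOM protection) installs a strong ortho-directing group that is removable under mild acid.

Step 7
Reactants: 11; 9
Product: 14 2-[2,4-dimethoxy-6-(2,4,6-trimethoxyphenoxy)phenoxy]-2',4,4',6-tetramethoxy-6'-(methoxymethoxy)-1,1'-biphenyl, via aryllithium 12 (not isolated), via arylzinc chloride 13 (not isolated)
Conditions: 11 (2.5 equiv), n-BuLi, TMEDA, THF, 0 °C; ZnCl2, THF, 0 °C to rt; then 9, Pd2(dba)3 (2.5 mol %), RuPhos (10 mol %), THF/NMP, 80 °C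
Reagents that add atoms: none
Why: Directed ortho-metalation should occur between OMOM and OMe (cooperative direction, favoured over the site between two OMe groups), and Negishi coupling of the derived arylzinc with a bulky dialkylbiarylphosphine ligand is a known way to tetra-ortho-substituted biaryls; the axis forms without stereocontrol.

Step 8
Reactants: 14
Product: 15 2'-[2,4-dimethoxy-6-(2,4,6-trimethoxyphenoxy)phenoxy]-4,4',6,6'-tetramethoxy-[1,1'-biphenyl]-2-ol
Conditions: 3 M HCl, MeOH/THF, 50 °C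
Reagents that add atoms: none
Why: Acid-catalysed acetal cleavage removes the MOM group while aryl methyl ethers and diaryl ethers are inert, freeing the ring E phenol.

Step 9
Reactants: 2
Product: 16 3-bromo-2-fluoro-4,6-dimethoxybenzaldehyde
Conditions: NBS, MeCN, 0 °C to rt
Reagents that add atoms: N-bromosuccinimide, O=C1CCC(=O)N1Br
Why: Electrophilic aromatic bromination should favour C-3, which is ortho to 4-OMe, para to 6-OMe and flanked only by the small fluorine, over C-5 wedged between two OMe groups, as in the C-5 bromination of 2,4-dimethoxybenzaldehyde.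

Step 10
Reactants: 16
Product: 17 2-(3-bromo-2-fluoro-4,6-dimethoxyphenyl)-1,3-dioxolane
Conditions: HOCH2CH2OH, TsOH (cat.), toluene, reflux, Dean–Stark
Reagents that add atoms: ethane-1,2-diol, OCCO
Why: Acid-catalysed acetalisation masks the formyl group and so switches off the SNAr activation of the C–F bond for the next step.

Step 11
Reactants: 15; 17
Product: 19 3-({2'-[2,4-dimethoxy-6-(2,4,6-trimethoxyphenoxy)phenoxy]-4,4',6,6'-tetramethoxy-[1,1'-biphenyl]-2-yl}oxy)-2-fluoro-4,6-dimethoxybenzaldehyde, via dioxolane 18 (not isolated)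
Conditions: 17 (3 equiv), CuI (0.3 equiv), 2,2,6,6-tetramethylheptane-3,5-dione (0.6 equiv), Cs2CO3, NMP, 120 °C; then 1 M HCl, THF, rt
Reagents that add atoms: water, O
Why: Ullmann diaryl ether synthesis with a diketone ligand at the C–Br bond, the only reactive site because the acetal leaves the C–F bond unactivated; the acidic work-up returns the aldehyde and so re-arms the fluorine.

Step 12
Reactants: 20 4-(benzyloxy)-3-methoxyphenol
Product: 21 4-(benzyloxy)-2-bromo-5-methoxyphenol
Conditions: NBS, CH2Cl2, −78 to 0 °C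
Reagents that add atoms: N-bromosuccinimide, O=C1CCC(=O)N1Br
Why: Electrophilic bromination goes to the unhindered carbon that is ortho to OH and para to OMe, which is the future biaryl carbon of ring C.

Step 13
Reactants: 21; 2
Product: 22 2-[4-(benzyloxy)-2-bromo-5-methoxyphenoxy]-4,6-dimethoxybenzaldehyde
Conditions: K2CO3, DMF, 110 °C
Reagents that add atoms: none
Why: SNAr at the formyl-activated C–F bond forms the B–O–C ether, the unactivated aryl bromide being inert to phenoxide.

Step 14
Reactants: 22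
Product: 24 2-[4-(benzyloxy)-2-bromo-5-methoxyphenoxy]-4,6-dimethoxyphenol, via aryl formate 23 (not isolated)
Conditions: mCPBA, CH2Cl2, 0 °C to rt; then K2CO3 (cat.), MeOH, rt
Reagents that add atoms: mCPBA, OOC(=O)c1cccc(Cl)c1
Why: Baeyer–Villiger oxidation and formate methanolysis convert the formyl carbon into the ring B phenol that will carry ring A; benzyl ether and aryl bromide are unaffected.

Step 15
Reactants: 24; 25 (3,5-dimethoxyphenyl)boronic acid
Product: 26 1-(benzyloxy)-5-bromo-4-[2-(3,5-dimethoxyphenoxy)-3,5-dimethoxyphenoxy]-2-methoxybenzene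
Conditions: 25 (3 equiv), Cu(OAc)2 (0.3 equiv), pyridine, 4 Å MS, O2 (1 atm), CH2Cl2, rt
Reagents that add atoms: none
Why: Chan–Lam O-arylation works at room temperature through an aryl copper phenoxide and does not touch the aryl bromide, which an Ullmann coupling with an aryl halide would.

Step 16
Reactants: 26
Product: 27 2-(benzyloxy)-6-(3,5-dimethoxyphenoxy)-3,7,9-trimethoxydibenzo[b,d]furan
Conditions: Pd(OAc)2 (5 mol %), PCy3·HBF4 (10 mol %), K2CO3, DMA, 130 °C
Reagents that add atoms: none
Why: Palladium-catalysed intramolecular direct arylation (oxidative addition into C–Br, then concerted metalation–deprotonation) can only reach the single free ortho C–H of ring B, which closes the furan ring regiospecifically.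

Step 17
Reactants: 27
Product: 28 6-(3,5-dimethoxyphenoxy)-3,7,9-trimethoxydibenzo[b,d]furan-2-ol
Conditions: H2 (1 atm), Pd/C, EtOAc/MeOH, rt
Reagents that add atoms: none
Why: Hydrogenolysis of the benzyl ether frees the C-2 phenol selectively, since methyl and aryl ethers are stable and no halogen remains.

Step 18
Reactants: 28; 19
Product: 29 2-{[6-(3,5-dimethoxyphenoxy)-3,7,9-trimethoxydibenzo[b,d]furan-2-yl]oxy}-3-({2'-[2,4-dimethoxy-6-(2,4,6-trimethoxyphenoxy)phenoxy]-4,4',6,6'-tetramethoxy-[1,1'-biphenyl]-2-yl}oxy)-4,6-dimethoxybenzaldehyde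
Conditions: Cs2CO3, DMSO, 110 °C
Reagents that add atoms: none
Why: SNAr of the guaiacol-type phenoxide of 28 at the fluorine ortho to the formyl group of 19 joins the two halves through the ring C–O–ring D ether.

Step 19
Reactants: 29
Product: 31 the phenol of 29, in which the formyl group on ring D is replaced by OH (one free OH, sixteen OMe), via aryl formate 30 (not isolated)
Conditions: mCPBA, CH2Cl2, 0 °C; then K2CO3 (cat.), MeOH, rt
Reagents that add atoms: mCPBA, OOC(=O)c1cccc(Cl)c1
Why: Baeyer–Villiger oxidation with migration of the 2,6-dioxygenated ring D aryl group and formate methanolysis place the only free OH of the molecule ortho to the C–O–D ether oxygen.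

Step 20
Reactants: 31
Product: 32 hexadecamethyl ether of the target (the dibenzo-1,4-dioxin with all sixteen OH as OMe)
Conditions: Pd(OAc)2 (10 mol %), 1,3-bis(2,6-diisopropylphenyl)imidazolium chloride (20 mol %), 4,5-diazafluoren-9-one (10 mol %), sodium 2,4,6-trimethylbenzoate (0.5 equiv), K2CO3 (2 equiv), air (1 atm), mesitylene, 120 °C
Reagents that add atoms: none
Why: Proposed new method: the phenoxide of 31 binds divalent palladium, carboxylate-assisted concerted metalation–deprotonation at ring C C-1 gives a seven-membered aryl palladium aryloxide, and C–O reductive elimination forms the bond and releases zerovalent palladium, which air reoxidises; the closest known reaction types are the palladium-catalysed, phenol-directed C–H activation/C–O cyclisation of 2-arylphenols to dibenzofurans under these aerobic conditions and the carboxylate-directed C–H lactonisation of 2-arylbenzoic acids, which also passes a seven-membered palladacycle to a six-membered C–O ring. The 1,4-dioxin ring closes by intramolecular C–O reductive elimination from that palladacycle onto an aromatic carbon, and no stereocentre is formed. The step needs site selectivity for ring C C-1, which the substrate secures because the other ortho carbon of the ring C ether oxygen carries OMe, the next nearest C–H (ring E C-2) would need an eight-membered palladacycle, and every other diaryl ether has a ring with both ortho positions substituted, so dibenzofuran-type C–C closure is impossible. It needs chemoselectivity for one oxygen, which is secured because 31 has a single free OH. C-1 is meta to the two donor oxygens of ring C and would not be chosen by an innate oxidative phenol coupling, which is why the oxidant is a metal held on the phenoxide and not a free one-electron oxidant.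

Step 21
Reactants: 32
Product: 33 CNP0192765.0 (target)
Conditions: BBr3 (40 equiv), CH2Cl2, −78 °C to rt; then MeOH, H2O, under argon
Reagents that add atoms: none
Why: Lewis acid-mediated cleavage of aryl methyl ethers (bromide attacks the methyl group of the boron-complexed ether) removes all sixteen methyl groups, while diaryl ether, furan and dioxin C(sp2)–O bonds should not be cleaved.

**Compound list**

1 | 2,4,6-trimethoxyphenol | COc1cc(OC)c(O)c(OC)c1 | starting material
2 | 2-fluoro-4,6-dimethoxybenzaldehyde | O=Cc1c(F)cc(OC)cc1OC | starting material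
3 | 2,4-dimethoxy-6-(2,4,6-trimethoxyphenoxy)benzaldehyde | O=Cc1c(Oc2c(OC)cc(OC)cc2OC)cc(OC)cc1OC | intermediate
4 | 2,4-dimethoxy-6-(2,4,6-trimethoxyphenoxy)phenyl formate | O=COc1c(Oc2c(OC)cc(OC)cc2OC)cc(OC)cc1OC | intermediate
5 | 2,4-dimethoxy-6-(2,4,6-trimethoxyphenoxy)phenol | Oc1c(Oc2c(OC)cc(OC)cc2OC)cc(OC)cc1OC | intermediate
6 | 2-[2,4-dimethoxy-6-(2,4,6-trimethoxyphenoxy)phenoxy]-4,6-dimethoxybenzaldehyde | O=Cc1c(Oc2c(Oc3c(OC)cc(OC)cc3OC)cc(OC)cc2OC)cc(OC)cc1OC | intermediate
7 | formate of phenol 8 | O=COc1c(Oc2c(Oc3c(OC)cc(OC)cc3OC)cc(OC)cc2OC)cc(OC)cc1OC | intermediate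
8 | 2-[2,4-dimethoxy-6-(2,4,6-trimethoxyphenoxy)phenoxy]-4,6-dimethoxyphenol | Oc1c(Oc2c(Oc3c(OC)cc(OC)cc3OC)cc(OC)cc2OC)cc(OC)cc1OC | intermediate
9 | triflate of phenol 8 | O=S(=O)(Oc1c(Oc2c(Oc3c(OC)cc(OC)cc3OC)cc(OC)cc2OC)cc(OC)cc1OC)C(F)(F)F | intermediate
10 | 3,5-dimethoxyphenol | COc1cc(O)cc(OC)c1 | starting material
11 | 1,3-dimethoxy-5-(methoxymethoxy)benzene | COCOc1cc(OC)cc(OC)c1 | intermediate
12 | 2,4-dimethoxy-6-(methoxymethoxy)phenyllithium | [Li]c1c(OC)cc(OC)cc1OCOC | intermediate
13 | [2,4-dimethoxy-6-(methoxymethoxy)phenyl]zinc chloride | Cl[Zn]c1c(OC)cc(OC)cc1OCOC | intermediate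
14 | MOM-protected E–F–G–H tetramer (biaryl) | COCOc1cc(OC)cc(OC)c1-c1c(Oc2c(Oc3c(OC)cc(OC)cc3OC)cc(OC)cc2OC)cc(OC)cc1OC | intermediate
15 | E–F–G–H tetramer with free ring E phenol | Oc1cc(OC)cc(OC)c1-c1c(Oc2c(Oc3c(OC)cc(OC)cc3OC)cc(OC)cc2OC)cc(OC)cc1OC | intermediate
16 | 3-bromo-2-fluoro-4,6-dimethoxybenzaldehyde | O=Cc1c(F)c(Br)c(OC)cc1OC | intermediate
17 | 2-(3-bromo-2-fluoro-4,6-dimethoxyphenyl)-1,3-dioxolane | Fc1c(Br)c(OC)cc(OC)c1C1OCCO1 | intermediate
18 | 1,3-dioxolane of aldehyde 19 | Fc1c(Oc2cc(OC)cc(OC)c2-c2c(Oc3c(Oc4c(OC)cc(OC)cc4OC)cc(OC)cc3OC)cc(OC)cc2OC)c(OC)cc(OC)c1C1OCCO1 | intermediate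
19 | D–E–F–G–H pentamer, 2-fluorobenzaldehyde on ring D | O=Cc1c(F)c(Oc2cc(OC)cc(OC)c2-c2c(Oc3c(Oc4c(OC)cc(OC)cc4OC)cc(OC)cc3OC)cc(OC)cc2OC)c(OC)cc1OC | intermediate
20 | 4-(benzyloxy)-3-methoxyphenol | COc1cc(O)ccc1OCc1ccccc1 | starting material
21 | 4-(benzyloxy)-2-bromo-5-methoxyphenol | COc1cc(O)c(Br)cc1OCc1ccccc1 | intermediate
22 | 2-[4-(benzyloxy)-2-bromo-5-methoxyphenoxy]-4,6-dimethoxybenzaldehyde | O=Cc1c(Oc2cc(OC)c(OCc3ccccc3)cc2Br)cc(OC)cc1OC | intermediate
23 | formate of phenol 24 | O=COc1c(Oc2cc(OC)c(OCc3ccccc3)cc2Br)cc(OC)cc1OC | intermediate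
24 | 2-[4-(benzyloxy)-2-bromo-5-methoxyphenoxy]-4,6-dimethoxyphenol | Oc1c(Oc2cc(OC)c(OCc3ccccc3)cc2Br)cc(OC)cc1OC | intermediate
25 | (3,5-dimethoxyphenyl)boronic acid | OB(O)c1cc(OC)cc(OC)c1 | starting material
26 | 1-(benzyloxy)-5-bromo-4-[2-(3,5-dimethoxyphenoxy)-3,5-dimethoxyphenoxy]-2-methoxybenzene | COc1cc(OC)cc(Oc2c(Oc3cc(OC)c(OCc4ccccc4)cc3Br)cc(OC)cc2OC)c1 | intermediate
27 | 2-(benzyloxy)-6-(3,5-dimethoxyphenoxy)-3,7,9-trimethoxydibenzo[b,d]furan | COc1cc(OC)cc(Oc2c(OC)cc(OC)c3c2oc2cc(OC)c(OCc4ccccc4)cc23)c1 | intermediate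
28 | 6-(3,5-dimethoxyphenoxy)-3,7,9-trimethoxydibenzo[b,d]furan-2-ol | COc1cc(OC)cc(Oc2c(OC)cc(OC)c3c2oc2cc(OC)c(O)cc23)c1 | intermediate
29 | octamer aldehyde (ring D: CHO flanked by OMe and the O–ring C ether) | COc1cc(OC)cc(Oc2c(OC)cc(OC)c3c2oc2cc(OC)c(Oc4c(C=O)c(OC)cc(OC)c4Oc5cc(OC)cc(OC)c5-c6c(Oc7c(Oc8c(OC)cc(OC)cc8OC)cc(OC)cc7OC)cc(OC)cc6OC)cc23)c1 | intermediate
30 | formate of phenol 31 | COc1cc(OC)cc(Oc2c(OC)cc(OC)c3c2oc2cc(OC)c(Oc4c(OC=O)c(OC)cc(OC)c4Oc5cc(OC)cc(OC)c5-c6c(Oc7c(Oc8c(OC)cc(OC)cc8OC)cc(OC)cc7OC)cc(OC)cc6OC)cc23)c1 | intermediate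
31 | octamer phenol (ring D OH ortho to the O–ring C ether; sixteen OMe) | COc1cc(OC)cc(Oc2c(OC)cc(OC)c3c2oc2cc(OC)c(Oc4c(O)c(OC)cc(OC)c4Oc5cc(OC)cc(OC)c5-c6c(Oc7c(Oc8c(OC)cc(OC)cc8OC)cc(OC)cc7OC)cc(OC)cc6OC)cc23)c1 | intermediate
32 | hexadecamethyl ether of the target | COc1cc(OC)cc(Oc2c(OC)cc(OC)c3c2oc2cc(OC)c4c(c23)Oc2c(OC)cc(OC)c(Oc3cc(OC)cc(OC)c3-c3c(OC)cc(OC)cc3Oc3c(OC)cc(OC)cc3Oc3c(OC)cc(OC)cc3OC)c2O4)c1 | intermediate
33 | CNP0192765.0 | Oc1cc(O)cc(Oc2c(O)cc(O)c3c2oc2cc(O)c4c(c23)Oc2c(O)cc(O)c(Oc3cc(O)cc(O)c3-c3c(O)cc(O)cc3Oc3c(O)cc(O)cc3Oc3c(O)cc(O)cc3O)c2O4)c1 | target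

**Count**

Total steps: 21. Longest linear sequence: 12 steps (steps 1, 2, 3, 4, 5, 7, 8, 11, 18, 19, 20, 21).

**Steps most likely to fail**

1. Step 20 (proposed new method). The palladation at ring C C-1 may not occur, because this C–H lies in the bay of the dibenzofuran next to the C-9 methoxy group. The C–O reductive elimination from divalent palladium may also be slower than oxidation of the electron-rich para-methoxyphenol to a quinone with loss of a methyl group.
Fallback (halogen-based closure, known chemistry), setting out from 28 and returning at 32: carbamoylation (Et2NCOCl, NaH, THF) should give the O-aryl N,N-diethylcarbamate F1. Directed ortho-metalation (s-BuLi, TMEDA, THF, −78 °C) at the only free ortho position, C-1, gives the aryllithium F2, which is quenched with 1,2-dibromotetrachloroethane to give the 1-bromo carbamate F3. KOH in EtOH at reflux frees the 1-bromo phenol F4. SNAr with 19 under the conditions of step 18 gives the bromo aldehyde F5. Baeyer–Villiger oxidation and methanolysis as in step 19 give the bromo phenol F7 through the formate F6. Intramolecular Ullmann etherification (CuI, N,N-dimethylglycine, Cs2CO3, dioxane, 110 °C) then forms the same C–O bond and gives 32.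

2. Step 11. Copper insertion and ligand exchange at the di-ortho-substituted, electron-rich C–Br bond may be too slow for the bulky ortho-aryl phenoxide of 15, so that hydrodebromination of 17 or no conversion results.
Fallback (ring D as a quinone electrophile), setting out from 15 and 28 and returning at 31, so that steps 18 and 19 are skipped: 2-methoxy-1,4-benzoquinone is dibrominated on its unsubstituted C=C (Br2, NaOAc, AcOH) to 2,3-dibromo-5-methoxy-1,4-benzoquinone F8. The phenoxide of 15 (K2CO3, DMF, 0 °C) should displace, by addition–elimination, the bromide β to the carbonyl that the methoxy group does not deactivate, giving the aryloxy bromoquinone F9. The phenoxide of 28 displaces the second bromide to give the bis(aryloxy)quinone F10. Na2S2O4 reduces it to the hydroquinone F11. One equivalent of MeI with K2CO3 in acetone should methylate the less hindered OH (flanked by H) and leave the OH flanked by OMe and OAr, which is 31.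

3. Step 7. Transmetalation and reductive elimination at a biaryl bond with four ortho oxygen substituents may be slower than protodemetalation of the arylzinc and loss of the triflate.
Fallback (addition to a dearomatised ring F instead of cross-coupling), setting out from 8 and returning at 14: PhI(OAc)2 in MeOH at 0 °C should oxidise the para-methoxyphenol 8 to the para-quinone monoketal F12. The aryllithium 12, made from 11 as in step 7, adds 1,2 to the carbonyl (THF, −78 °C) to give the quinol ketal F13. Zn in AcOH effects reductive aromatisation with loss of water and methanol and gives 14.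

**Further compounds**

F1 | step 20 | O-aryl N,N-diethylcarbamate of 28 | COc1cc(OC)cc(Oc2c(OC)cc(OC)c3c2oc2cc(OC)c(OC(=O)N(CC)CC)cc23)c1
F2 | step 20 | C-1 lithiated carbamate | COc1cc(OC)cc(Oc2c(OC)cc(OC)c3c2oc2cc(OC)c(OC(=O)N(CC)CC)c([Li])c23)c1
F3 | step 20 | 1-bromo carbamate | COc1cc(OC)cc(Oc2c(OC)cc(OC)c3c2oc2cc(OC)c(OC(=O)N(CC)CC)c(Br)c23)c1
F4 | step 20 | 1-bromo-6-(3,5-dimethoxyphenoxy)-3,7,9-trimethoxydibenzo[b,d]furan-2-ol | COc1cc(OC)cc(Oc2c(OC)cc(OC)c3c2oc2cc(OC)c(O)c(Br)c23)c1
F5 | step 20 | 1-bromo analogue of aldehyde 29 | COc1cc(OC)cc(Oc2c(OC)cc(OC)c3c2oc2cc(OC)c(Oc4c(C=O)c(OC)cc(OC)c4Oc5cc(OC)cc(OC)c5-c6c(Oc7c(Oc8c(OC)cc(OC)cc8OC)cc(OC)cc7OC)cc(OC)cc6OC)c(Br)c23)c1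
F6 | step 20 | 1-bromo analogue of formate 30 | COc1cc(OC)cc(Oc2c(OC)cc(OC)c3c2oc2cc(OC)c(Oc4c(OC=O)c(OC)cc(OC)c4Oc5cc(OC)cc(OC)c5-c6c(Oc7c(Oc8c(OC)cc(OC)cc8OC)cc(OC)cc7OC)cc(OC)cc6OC)c(Br)c23)c1
F7 | step 20 | 1-bromo analogue of phenol 31 | COc1cc(OC)cc(Oc2c(OC)cc(OC)c3c2oc2cc(OC)c(Oc4c(O)c(OC)cc(OC)c4Oc5cc(OC)cc(OC)c5-c6c(Oc7c(Oc8c(OC)cc(OC)cc8OC)cc(OC)cc7OC)cc(OC)cc6OC)c(Br)c23)c1
F8 | step 11 | 2,3-dibromo-5-methoxy-1,4-benzoquinone | COC1=CC(=O)C(Br)=C(Br)C1=O
F9 | step 11 | 2-bromo-5-methoxy-3-(ring E aryloxy)-1,4-benzoquinone | COC1=CC(=O)C(Oc2cc(OC)cc(OC)c2-c2c(Oc3c(Oc4c(OC)cc(OC)cc4OC)cc(OC)cc3OC)cc(OC)cc2OC)=C(Br)C1=O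
F10 | step 11 | bis(aryloxy)methoxyquinone (ring D as 1,4-benzoquinone) | COc1cc(OC)cc(Oc2c(OC)cc(OC)c3c2oc2cc(OC)c(OC4=C(Oc5cc(OC)cc(OC)c5-c6c(Oc7c(Oc8c(OC)cc(OC)cc8OC)cc(OC)cc7OC)cc(OC)cc6OC)C(=O)C=C(OC)C4=O)cc23)c1
F11 | step 11 | hydroquinone of F10 | COc1cc(OC)cc(Oc2c(OC)cc(OC)c3c2oc2cc(OC)c(Oc4c(O)c(OC)cc(O)c4Oc5cc(OC)cc(OC)c5-c6c(Oc7c(Oc8c(OC)cc(OC)cc8OC)cc(OC)cc7OC)cc(OC)cc6OC)cc23)c1
F12 | step 7 | para-quinone monoketal of 8 (4,4-dimethoxycyclohexa-2,5-dienone) | COC1=CC(OC)(OC)C=C(Oc2c(Oc3c(OC)cc(OC)cc3OC)cc(OC)cc2OC)C1=O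
F13 | step 7 | quinol ketal from addition of 12 to F12 | COC1=CC(OC)(OC)C=C(Oc2c(Oc3c(OC)cc(OC)cc3OC)cc(OC)cc2OC)C1(O)c1c(OC)cc(OC)cc1OCOC
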